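**Plan**

Locants: chroman O1–C8a, side chain C1'–C6', cyclohexene C1''–C6'' (C1'' carries the chain, C2'' one methyl, C6'' two). The same locants are used for the open-chain precursors.
Cuts, in retrosynthetic order: O1–C8a (aryl ether), C2–CH3, C1''–C6'' (the carbocycle opens to a linear polyene), C1'=C2', C3–C4.
Enabling feature: C2'–C6' and C1''–C6', with their four methyl groups, form one unbroken head-to-tail C15 farnesane chain. The 2,6,6-trimethylcyclohexene is its two distal isoprene units joined through C1''–C6'', so opening that bond leads back to (2E,6E)-farnesal.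
Forward order: the chain is joined first (C3–C4 by alkylation, C1'=C2' by olefination). The cyclohexene then closes by cation–olefin cyclisation, C2 is made quaternary, and the dihydropyran ring closes last onto the purchased arene.
Stereochemistry: C3'=C4' (E) comes from farnesol and C1'=C2' (E) from the phosphonate olefination. C2 (R) comes from catalyst-controlled methyl addition to the Si face of the ketone, and the later ring closure at oxygen leaves the C2–O bond intact.

Key step: step 4

Assumption: the ligand enantiomer that delivers alkyl groups to the Si face of aryl alkyl ketones is taken to do the same here, with the dienyl arm in the place of the aryl group; if the sense proves opposite, the mirror-image ligand is used.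

**Step 1**
Reactants: 1 (2E,6E)-farnesol
Product: 2 (2E,6E)-farnesal
Conditions: TEMPO (cat.), PhI(OAc)2, CH2Cl2, rt
Reagents that add atoms: none
Why: Oxoammonium (TEMPO/hypervalent iodine) oxidation of a primary allylic alcohol stops at the enal under nearly neutral conditions, so the 2E alkene keeps its geometry and the two isolated alkenes are untouched.

**Step 2**
Reactants: 3 dimethyl (2-oxopropyl)phosphonate; 4 methyl 3-(bromomethyl)-4-fluorobenzoate
Product: 6 methyl 3-[4-(dimethoxyphosphoryl)-3-oxobutyl]-4-fluorobenzoate, via phosphonate dianion 5 (not isolated)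
Conditions: 3, NaH, THF, 0 °C; n-BuLi, 0 °C; 4, −78 → −20 °C; then 1 M HCl
Reagents that add atoms: none
Why: γ-Alkylation of a β-ketophosphonate dianion, in which the terminal carbanion of 5 (the last formed and most reactive site) displaces the benzylic bromide by SN2 at low temperature faster than it can reach the ester or the C–F carbon, and the product is shielded as its stabilised monoanion until the quench.

**Step 3**
Reactants: 2 (2E,6E)-farnesal; 6 methyl 3-[4-(dimethoxyphosphoryl)-3-oxobutyl]-4-fluorobenzoate
Product: 7 methyl 4-fluoro-3-[(4E,6E,10E)-7,11,15-trimethyl-3-oxohexadeca-4,6,10,14-tetraen-1-yl]benzoate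
Conditions: LiCl, i-Pr2NEt, MeCN, rt
Reagents that add atoms: none
Why: Horner–Wadsworth–Emmons olefination under Masamune–Roush conditions, in which the lithium-chelated β-ketophosphonate is deprotonated by a mild amine, adds reversibly to the enal and collapses to the E enone, forming C1'=C2' without disturbing the 2E alkene of farnesal.

**Step 4**
Reactants: 7 methyl 4-fluoro-3-[(4E,6E,10E)-7,11,15-trimethyl-3-oxohexadeca-4,6,10,14-tetraen-1-yl]benzoate
Product: 10 methyl 4-fluoro-3-[(4E,6E)-7-methyl-3-oxo-9-(2,6,6-trimethylcyclohex-1-en-1-yl)nona-4,6-dien-1-yl]benzoate, via cyclohex-2-enyl isomer 8 (not isolated), via exo-methylidene isomer 9 (not isolated)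
Conditions: conc. H2SO4, AcOH–CH2Cl2, −5 to 0 °C, short contact (HPLC control); then ice/aq NaHCO3
Reagents that add atoms: none
Why: The acid first protonates the carbonyl oxygens and then adds H+ in the Markovnikov sense to the remote isopropylidene alkene C5''=C6''; the tertiary C6'' cation is captured through C1'' by the neighbouring isolated C1''=C2'' alkene (new bond C1''–C6''), and the resulting tertiary C2'' cation loses a proton. The closest known reaction type is the Brønsted-acid cation–olefin monocyclisation of polyprenyl chains whose head alkene is tied to an acceptor (farnesoic acid to monocyclofarnesoic acid, geranyl sulfones to β-cyclogeranyl sulfones, pseudoionone to ionones). The one ring closes in the 6-endo-trig mode with respect to C1''=C2'' through a chair-like fold, whereas protonation of the inner alkene simply reverts, because from C2'' the tail alkene could only close a four- or five-membered ring. No stereocentre remains, since C1'' is stereogenic only in the kinetic isomers 8 and 9, which re-enter the C2'' cation by reprotonation and should drain into the tetrasubstituted, thermodynamically preferred alkene of 10. The selectivity needed is one ring and not two, and the substrate secures it: C3'=C4' is the end of an O-protonated dienone (a hydroxypentadienyl cation with positive charge at C4'), so its attack on C2'' would build a dication and should be far slower than proton loss, while the first closure uses an unperturbed trisubstituted alkene. That second closure is the ionone-forming reaction, so it is only slow and not forbidden, and the same protonation lowers the rotation barrier at C3'=C4'; the run is therefore held at or below 0 °C in sulfuric–acetic acid rather than a superacid and is quenched once 8 and 9 have converged on 10, conditions under which the electron-poor fluoroarene resists Friedel–Crafts attack and the methyl ester survives.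

**Step 5**
Reactants: 10 methyl 4-fluoro-3-[(4E,6E)-7-methyl-3-oxo-9-(2,6,6-trimethylcyclohex-1-en-1-yl)nona-4,6-dien-1-yl]benzoate
Product: 11 methyl 4-fluoro-3-[(3R,4E,6E)-3-hydroxy-3,7-dimethyl-9-(2,6,6-trimethylcyclohex-1-en-1-yl)nona-4,6-dien-1-yl]benzoate
Conditions: Me2Zn, Ti(Oi-Pr)4, trans-1,2-bis(2-exo-hydroxybornane-10-sulfonamido)cyclohexane (10 mol %), toluene–hexane, rt; then H2O, Celite
Reagents that add atoms: dimethylzinc, C[Zn]C
Why: Titanium-catalysed enantioselective 1,2-addition of a dialkylzinc to a ketone, established for acyclic conjugated enones, in which the chiral bis(sulfonamido)titanium complex distinguishes the flat dienyl arm from the sp3 CH2CH2Ar arm and delivers methyl to the Si face of C=O, setting the carbinol centre as R (the later C2) while the ester and the C–F bond stay inert.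

**Step 6**
Reactants: 11 methyl 4-fluoro-3-[(3R,4E,6E)-3-hydroxy-3,7-dimethyl-9-(2,6,6-trimethylcyclohex-1-en-1-yl)nona-4,6-dien-1-yl]benzoate
Product: 13 methyl (2R)-2-methyl-2-[(1E,3E)-4-methyl-6-(2,6,6-trimethylcyclohex-1-en-1-yl)hexa-1,3-dien-1-yl]-3,4-dihydro-2H-chromene-6-carboxylate, via sodium alkoxide 12 (not isolated)
Conditions: NaH, DMF (high dilution), 0 → 40 °C
Reagents that add atoms: none
Why: Intramolecular SNAr (addition–elimination through a Meisenheimer adduct), in which the tertiary alkoxide 12 attacks the fluorine-bearing carbon activated by the para ester to close a six-membered ring, and since only the O–H and C–F bonds change, the R centre is carried over unchanged.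

**Step 7**
Reactants: 13 methyl (2R)-2-methyl-2-[(1E,3E)-4-methyl-6-(2,6,6-trimethylcyclohex-1-en-1-yl)hexa-1,3-dien-1-yl]-3,4-dihydro-2H-chromene-6-carboxylate
Product: 15 (2R)-2-methyl-2-[(1E,3E)-4-methyl-6-(2,6,6-trimethylcyclohex-1-en-1-yl)hexa-1,3-dien-1-yl]-3,4-dihydro-2H-chromene-6-carboxylic acid, via lithium carboxylate 14 (not isolated)
Conditions: LiOH, THF–MeOH–H2O, 40 °C; then cold 0.5 M HCl to pH 4–5
Reagents that add atoms: lithium hydroxide, [Li+].[OH-]
Why: Base-mediated ester hydrolysis (BAc2 saponification) touches neither the aryl ether, the diene nor C2, and acidification only to pH 4–5 in the cold avoids ionising the tertiary dienylic aryl ether.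

**Compound list**

1 | (2E,6E)-farnesol | CC(C)=CCC/C(C)=C/CC/C(C)=C/CO | starting material
2 | (2E,6E)-farnesal | CC(C)=CCC/C(C)=C/CC/C(C)=C/C=O | intermediate
3 | dimethyl (2-oxopropyl)phosphonate | CC(=O)CP(=O)(OC)OC | starting material
4 | methyl 3-(bromomethyl)-4-fluorobenzoate | COC(=O)c1ccc(F)c(CBr)c1 | starting material
5 | sodium lithium 1,3-dianion of dimethyl (2-oxopropyl)phosphonate (not isolated) | [Na+].[Li+].[CH2-]C(=O)[CH-]P(=O)(OC)OC | intermediate
6 | methyl 3-[4-(dimethoxyphosphoryl)-3-oxobutyl]-4-fluorobenzoate | COC(=O)c1ccc(F)c(CCC(=O)CP(=O)(OC)OC)c1 | intermediate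
7 | methyl 4-fluoro-3-[(4E,6E,10E)-7,11,15-trimethyl-3-oxohexadeca-4,6,10,14-tetraen-1-yl]benzoate | CC(C)=CCC/C(C)=C/CC/C(C)=C/C=C/C(=O)CCc1cc(C(=O)OC)ccc1F | intermediate
8 | methyl 4-fluoro-3-[(4E,6E)-7-methyl-3-oxo-9-(2,6,6-trimethylcyclohex-2-en-1-yl)nona-4,6-dien-1-yl]benzoate, racemic at ring C1'' (not isolated) | CC1=CCCC(C)(C)C1CC/C(C)=C/C=C/C(=O)CCc2cc(C(=O)OC)ccc2F | intermediate
9 | methyl 3-[(4E,6E)-9-(2,2-dimethyl-6-methylidenecyclohexyl)-7-methyl-3-oxonona-4,6-dien-1-yl]-4-fluorobenzoate, racemic at ring C1'' (not isolated) | C=C1CCCC(C)(C)C1CC/C(C)=C/C=C/C(=O)CCc2cc(C(=O)OC)ccc2F | intermediate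
10 | methyl 4-fluoro-3-[(4E,6E)-7-methyl-3-oxo-9-(2,6,6-trimethylcyclohex-1-en-1-yl)nona-4,6-dien-1-yl]benzoate | CC1=C(CC/C(C)=C/C=C/C(=O)CCc2cc(C(=O)OC)ccc2F)C(C)(C)CCC1 | intermediate
11 | methyl 4-fluoro-3-[(3R,4E,6E)-3-hydroxy-3,7-dimethyl-9-(2,6,6-trimethylcyclohex-1-en-1-yl)nona-4,6-dien-1-yl]benzoate | CC1=C(CC/C(C)=C/C=C/[C@](C)(O)CCc2cc(C(=O)OC)ccc2F)C(C)(C)CCC1 | intermediate
12 | sodium alkoxide of 11 (not isolated) | CC1=C(CC/C(C)=C/C=C/[C@](C)([O-])CCc2cc(C(=O)OC)ccc2F)C(C)(C)CCC1.[Na+] | intermediate
13 | methyl (2R)-2-methyl-2-[(1E,3E)-4-methyl-6-(2,6,6-trimethylcyclohex-1-en-1-yl)hexa-1,3-dien-1-yl]-3,4-dihydro-2H-chromene-6-carboxylate | CC1=C(CC/C(C)=C/C=C/[C@@]2(C)CCc3cc(C(=O)OC)ccc3O2)C(C)(C)CCC1 | intermediate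
14 | lithium carboxylate of 15 (not isolated) | CC1=C(CC/C(C)=C/C=C/[C@@]2(C)CCc3cc(C(=O)[O-])ccc3O2)C(C)(C)CCC1.[Li+] | intermediate
15 | (2R)-2-methyl-2-[(1E,3E)-4-methyl-6-(2,6,6-trimethylcyclohex-1-en-1-yl)hexa-1,3-dien-1-yl]-3,4-dihydro-2H-chromene-6-carboxylic acid (CNP0265961.1) | CC1=C(CC/C(C)=C/C=C/[C@@]2(C)CCc3cc(C(=O)O)ccc3O2)C(C)(C)CCC1 | target

**Totals and risks**

Total step count: 7. Longest linear sequence: 6 steps (steps 1, 3, 4, 5, 6, 7, or equally 2, 3, 4, 5, 6, 7).

**Step 4, most likely to fail.** Three things may go wrong: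
- The cascade may run on, with C3' attacking the C2'' cation to fuse a second six-membered ring.
- The ring-alkene isomers may not converge fully before that sets in.
- Rotation about C3'=C4' in the protonated dienone may erode the E geometry.

The fallback buys the carbocycle instead of closing it. It sets out from 6 and returns at 10. Commercial dihydro-β-ionone F1 is homologated by a Horner–Wadsworth–Emmons reaction with triethyl phosphonoacetate (NaH, THF) to ethyl (2E)-3-methyl-5-(2,6,6-trimethylcyclohex-1-en-1-yl)pent-2-enoate F2, and the minor Z ester is removed by chromatography. DIBAL-H reduction should give β-monocyclofarnesol F3, and TEMPO/PhI(OAc)2 oxidation β-monocyclofarnesal F4. Olefination of F4 with 6 under the conditions of step 3 gives 10.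

**Step 5.** Facial discrimination between an unbranched dienyl arm and a primary alkyl arm may be poor. Methyl transfer from zinc may be sluggish, and slow ester exchange with isopropoxide may blur the product. The fallback replaces asymmetric catalysis by resolution. It sets out from 10 and returns at 13. Chemoselective 1,2-addition of the organocerium reagent from MeMgBr and CeCl3 (THF, −78 °C) should give the racemic tertiary alcohol F5. NaH in DMF converts it through the racemic sodium alkoxide F6 into the racemic chroman ester F7. Preparative chromatography of F7 on a chiral stationary phase (SFC) delivers the R enantiomer 13.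

**Step 2.** The dianion may attack the ester or the activated C–F carbon, and proton transfer between product and dianion may lead to double alkylation. The fallback builds the same enone by arylation and aldol chemistry. It sets out from 2 and returns at 7.
- Heck arylation of but-3-en-2-ol F9 with methyl 3-bromo-4-fluorobenzoate F8 (Pd(OAc)2, Bu4NCl, NaHCO3, DMF, 80 °C), with in situ enol–ketone tautomerisation, should give methyl 4-fluoro-3-(3-oxobutyl)benzoate F10.
- LDA (1.0 equiv, THF, −78 °C) forms the kinetic methyl-side lithium enolate F11, which adds to 2 to give the racemic aldol adduct F12.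
- Acetylation (Ac2O, DMAP, Et3N) gives the β-acetoxy ketone F13, and E1cB elimination with DBU gives 7.

**Further compounds**

F1 | step 4 | dihydro-β-ionone, 4-(2,6,6-trimethylcyclohex-1-en-1-yl)butan-2-one (purchased) | CC1=C(CCC(C)=O)C(C)(C)CCC1
F2 | step 4 | ethyl (2E)-3-methyl-5-(2,6,6-trimethylcyclohex-1-en-1-yl)pent-2-enoate | CC1=C(CC/C(C)=C/C(=O)OCC)C(C)(C)CCC1
F3 | step 4 | β-monocyclofarnesol, (2E)-3-methyl-5-(2,6,6-trimethylcyclohex-1-en-1-yl)pent-2-en-1-ol | CC1=C(CC/C(C)=C/CO)C(C)(C)CCC1
F4 | step 4 | β-monocyclofarnesal, (2E)-3-methyl-5-(2,6,6-trimethylcyclohex-1-en-1-yl)pent-2-enal | CC1=C(CC/C(C)=C/C=O)C(C)(C)CCC1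
F5 | step 5 | racemic tertiary alcohol (racemate of 11) | CC1=C(CC/C(C)=C/C=C/C(C)(O)CCc2cc(C(=O)OC)ccc2F)C(C)(C)CCC1
F6 | step 5 | racemic sodium alkoxide (racemate of 12) | CC1=C(CC/C(C)=C/C=C/C(C)([O-])CCc2cc(C(=O)OC)ccc2F)C(C)(C)CCC1.[Na+]
F7 | step 5 | racemic chroman ester (racemate of 13) | CC1=C(CC/C(C)=C/C=C/C2(C)CCc3cc(C(=O)OC)ccc3O2)C(C)(C)CCC1
F8 | step 2 | methyl 3-bromo-4-fluorobenzoate (purchased) | COC(=O)c1ccc(F)c(Br)c1
F9 | step 2 | but-3-en-2-ol (purchased) | C=CC(C)O
F10 | step 2 | methyl 4-fluoro-3-(3-oxobutyl)benzoate | CC(=O)CCc1cc(C(=O)OC)ccc1F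
F11 | step 2 | kinetic lithium enolate of F10 | [Li+].C=C([O-])CCc1cc(C(=O)OC)ccc1F
F12 | step 2 | methyl 4-fluoro-3-[(6E,10E)-5-hydroxy-7,11,15-trimethyl-3-oxohexadeca-6,10,14-trien-1-yl]benzoate (racemic) | CC(C)=CCC/C(C)=C/CC/C(C)=C/C(O)CC(=O)CCc1cc(C(=O)OC)ccc1F
F13 | step 2 | methyl 3-[(6E,10E)-5-acetoxy-7,11,15-trimethyl-3-oxohexadeca-6,10,14-trien-1-yl]-4-fluorobenzoate (racemic) | CC(C)=CCC/C(C)=C/CC/C(C)=C/C(OC(C)=O)CC(=O)CCc1cc(C(=O)OC)ccc1F
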